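**Retrosynthetic overview**

1. Ring A is the methoxy ring (ketone arm on carbon 1, methoxy on carbon 3, bridging oxygen on carbon 4); ring B is the phenolic ring (arm on carbon 1, bridging oxygen on carbon 3, hydroxyl on carbon 4). The strategy rests on carbon 1 of each ring: it carries one 3-aryl-3-oxopropyl arm, has only CH neighbours and lies para to an oxygen, so both can travel as C–Br through a metal-free ether synthesis and then serve for C–C coupling.
2. Target 15 ⇐ global debenzylation of pentabenzyl ether 14.
3. 14 ⇐ two aryl–CH2 bonds (at carbon 1 of ring A and of ring B) by double Heck arylation of racemic aryl vinyl carbinol 11 with dibromide 6, each carbinol isomerising to its ketone in the same event.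
4. 6 ⇐ diaryl ether by SNAr of bromoguaiacol 1 on fluoroaldehyde 2, Dakin-type oxidation of the formyl group to the ring B hydroxyl, then benzylation; 11 ⇐ benzylation of aldehyde 7 and vinyl Grignard addition.
5. No ring is formed at any stage; all four benzene rings are purchased.

Key step: step 6

Remark on the chemistry: the ring B hydroxyl oxygen is brought in as a formyl group and unmasked by Dakin-type oxidation, not through a diazonium salt, because 2-aryloxybenzenediazonium ions are prone to Pschorr-type closure to dibenzofurans.

**Route**

Step 1
Reactants: 1 4-bromo-2-methoxyphenol; 2 4-bromo-2-fluorobenzaldehyde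
Product: 3 4-bromo-2-(4-bromo-2-methoxyphenoxy)benzaldehyde
Conditions: K2CO3, DMF, 110 °C
Reagents that add atoms: none
Why: Nucleophilic aromatic substitution (SNAr), in which the phenoxide of 1 displaces the fluoride ortho to the formyl group through a Meisenheimer adduct, fluoride being far more labile than the bromide para to the formyl group, so that the ether between carbon 4 of ring A and carbon 3 of ring B forms and both bromines are kept.

Step 2
Reactants: 3 4-bromo-2-(4-bromo-2-methoxyphenoxy)benzaldehyde
Product: 5 4-bromo-2-(4-bromo-2-methoxyphenoxy)phenol, via aryl formate 4 (not isolated)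
Conditions: mCPBA, CH2Cl2, 0 °C → rt; aq. NaHCO3 wash; then K2CO3 (cat.), MeOH, rt
Reagents that add atoms: 3-chloroperoxybenzoic acid (mCPBA), O=C(OO)c1cccc(Cl)c1
Why: Baeyer–Villiger (Dakin-type) oxidation, in which the ring bearing the ortho aryloxy donor migrates in the Criegee adduct in preference to hydride to give formate 4, whose methanolysis frees the hydroxyl on carbon 4 of ring B, while the aryl bromides and the diaryl ether are inert to the peracid.

Step 3
Reactants: 5 4-bromo-2-(4-bromo-2-methoxyphenoxy)phenol
Product: 6 1-(benzyloxy)-4-bromo-2-(4-bromo-2-methoxyphenoxy)benzene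
Conditions: BnBr, K2CO3, DMF, 50 °C
Reagents that add atoms: benzyl bromide, BrCc1ccccc1
Why: Williamson ether synthesis on the phenoxide, which masks the ring B hydroxyl as a benzyl ether that tolerates the palladium coupling and leaves at the end together with the other four.

Step 4
Reactants: 7 2,4-dihydroxybenzaldehyde
Product: 8 2,4-bis(benzyloxy)benzaldehyde
Conditions: BnBr (2.4 equiv), K2CO3, DMF, 60 °C
Reagents that add atoms: benzyl bromide, BrCc1ccccc1
Why: Twofold Williamson ether synthesis, in which excess benzyl bromide and gentle heating also alkylate the hydrogen-bonded 2-hydroxyl.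

Step 5
Reactants: 8 2,4-bis(benzyloxy)benzaldehyde; 9 vinylmagnesium bromide
Product: 11 rac-1-[2,4-bis(benzyloxy)phenyl]prop-2-en-1-ol, via bromomagnesium alkoxide 10 (not isolated)
Conditions: THF, −20 → 0 °C; then sat. aq. NH4Cl, 0 °C
Reagents that add atoms: vinylmagnesium bromide (9), C=C[Mg]Br
Why: Grignard 1,2-addition to the aldehyde, in which the new carbinol centre forms as a racemate without control because it becomes the carbonyl carbon in step 6, and the near-neutral quench avoids ionisation of the electron-rich benzylic allylic alcohol, which is used without chromatography on acidic silica.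

Step 6
Reactants: 6 1-(benzyloxy)-4-bromo-2-(4-bromo-2-methoxyphenoxy)benzene; 11 rac-1-[2,4-bis(benzyloxy)phenyl]prop-2-en-1-ol (two molecules react, 3 equiv used)
Product: 14 verbenachalcone pentabenzyl ether, via ring A monoketone 12 (not isolated), via ring B monoketone 13 (not isolated)
Conditions: Pd(OAc)2 (10 mol%), P(t-Bu)3·HBF4 (20 mol%), Cy2NMe (4 equiv), dioxane, 90 °C
Reagents that add atoms: none
Why: Heck–Mizoroki arylation of a secondary allylic alcohol with redox relay: each aryl bromide of 6 adds oxidatively to zerovalent palladium, the arylpalladium species inserts the monosubstituted alkene of 11 with the aryl group going to the unsubstituted terminus, and beta-hydride elimination of the carbinol hydrogen releases an enol that tautomerises to the ketone. The closest known reaction type is the Heck arylation of 1-arylprop-2-en-1-ols and of but-3-en-2-ol with aryl bromides, which gives beta-aryl ketones directly. No ring is closed and no stereocentre is created; the racemic carbinol centre becomes the carbonyl carbon. The step needs terminal regioselectivity, secured by the monosubstituted alkene and the unhindered bromine-bearing carbons (carbon 1 of ring A and of ring B), and hydride loss on the carbinol side, secured because elimination toward the benzylic CH2 is reversible through reinsertion whereas the enol-to-ketone tautomerisation is irreversible. A tertiary amine base keeps the ketone from being enolised for alpha-arylation, and the surplus of 11 covers carbinol lost by palladium hydride isomerisation to the propiophenone. The saturated chain thus appears without an alkene hydrogenation, and the benzyl ethers, methyl ether and diaryl ether are inert to the conditions.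

Step 7
Reactants: 14 verbenachalcone pentabenzyl ether
Product: 15 verbenachalcone
Conditions: H2 (1 atm), 10% Pd/C, EtOAc–MeOH, rt
Reagents that add atoms: none
Why: Catalytic hydrogenolysis of the five benzyl aryl ethers over palladium on carbon, in which the aryl ketones, deactivated as vinylogous esters by their ortho and para oxygen donors, the methyl ether and the diaryl ether should persist at 1 atm and room temperature.

**Compound list**

1 | 4-bromo-2-methoxyphenol | COc1cc(Br)ccc1O | starting material
2 | 4-bromo-2-fluorobenzaldehyde | O=Cc1ccc(Br)cc1F | starting material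
3 | 4-bromo-2-(4-bromo-2-methoxyphenoxy)benzaldehyde | COc1cc(Br)ccc1Oc1cc(Br)ccc1C=O | intermediate
4 | 4-bromo-2-(4-bromo-2-methoxyphenoxy)phenyl formate (not isolated) | COc1cc(Br)ccc1Oc1cc(Br)ccc1OC=O | intermediate
5 | 4-bromo-2-(4-bromo-2-methoxyphenoxy)phenol | COc1cc(Br)ccc1Oc1cc(Br)ccc1O | intermediate
6 | 1-(benzyloxy)-4-bromo-2-(4-bromo-2-methoxyphenoxy)benzene | COc1cc(Br)ccc1Oc1cc(Br)ccc1OCc1ccccc1 | intermediate
7 | 2,4-dihydroxybenzaldehyde | O=Cc1ccc(O)cc1O | starting material
8 | 2,4-bis(benzyloxy)benzaldehyde | O=Cc1ccc(OCc2ccccc2)cc1OCc1ccccc1 | intermediate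
9 | vinylmagnesium bromide | C=C[Mg]Br | starting material
10 | bromomagnesium 1-[2,4-bis(benzyloxy)phenyl]prop-2-en-1-olate (racemic, not isolated) | C=CC(O[Mg]Br)c1ccc(OCc2ccccc2)cc1OCc1ccccc1 | intermediate
11 | rac-1-[2,4-bis(benzyloxy)phenyl]prop-2-en-1-ol (racemate, centre left undefined) | C=CC(O)c1ccc(OCc2ccccc2)cc1OCc1ccccc1 | intermediate
12 | 1-[2,4-bis(benzyloxy)phenyl]-3-{4-[2-(benzyloxy)-5-bromophenoxy]-3-methoxyphenyl}propan-1-one (ring A coupled, ring B still brominated, not isolated) | COc1cc(CCC(=O)c2ccc(OCc3ccccc3)cc2OCc2ccccc2)ccc1Oc1cc(Br)ccc1OCc1ccccc1 | intermediate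
13 | 1-[2,4-bis(benzyloxy)phenyl]-3-[4-(benzyloxy)-3-(4-bromo-2-methoxyphenoxy)phenyl]propan-1-one (ring B coupled, ring A still brominated, not isolated) | COc1cc(Br)ccc1Oc1cc(CCC(=O)c2ccc(OCc3ccccc3)cc2OCc2ccccc2)ccc1OCc1ccccc1 | intermediate
14 | verbenachalcone pentabenzyl ether, 1-[2,4-bis(benzyloxy)phenyl]-3-[4-(benzyloxy)-3-(4-{3-[2,4-bis(benzyloxy)phenyl]-3-oxopropyl}-2-methoxyphenoxy)phenyl]propan-1-one | COc1cc(CCC(=O)c2ccc(OCc3ccccc3)cc2OCc2ccccc2)ccc1Oc1cc(CCC(=O)c2ccc(OCc3ccccc3)cc2OCc2ccccc2)ccc1OCc1ccccc1 | intermediate
15 | verbenachalcone | COc1cc(CCC(=O)c2ccc(O)cc2O)ccc1Oc1cc(CCC(=O)c2ccc(O)cc2O)ccc1O | target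

**Step count**

Total steps: 7. Longest linear sequence: 5 steps (steps 1, 2, 3, 6, 7); the carbinol branch (steps 4, 5) joins at step 6.

**Steps most likely to fail**

1. Step 6 (double Heck arylation–isomerisation). Oxidative addition into the two electron-rich bromides may stall after the first coupling, or palladium hydride may isomerise the carbinol to the saturated propiophenone faster than it is arylated, so that mono-coupled material accumulates. The fallback sets out from dibromide 6 and comes back to the route at target 15. Double bromine–lithium exchange (n-BuLi, THF, −78 °C) should give the dilithio diaryl ether F1, which is quenched with DMF to 4-(benzyloxy)-3-(4-formyl-2-methoxyphenoxy)benzaldehyde F2. Twofold Claisen–Schmidt condensation of F2 with commercial 1-[2,4-bis(benzyloxy)phenyl]ethanone F3 (KOH, EtOH–THF, rt) should give the (E,E)-bis-chalcone pentabenzyl ether F4. Hydrogenation of F4 (H2, Pd/C, EtOAc–MeOH, rt) should saturate both enone alkenes and cleave the five benzyl ethers in one operation to give 15.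

2. Step 2 (Dakin-type oxidation). Hydride may migrate instead of the aryl group in the Criegee adduct, because the para bromine lowers the migratory aptitude of ring B, and the benzoic acid would then form in place of the formate. The fallback sets out from phenol 1 and comes back to the route at dibromide 6, bypassing steps 1 to 3. Chan–Lam oxidative coupling of 1 with [2-(benzyloxy)-5-bromophenyl]boronic acid F5 (Cu(OAc)2 (20 mol%), pyridine, powdered molecular sieves, CH2Cl2, O2 balloon, rt) should form the diaryl ether bond between carbon 4 of ring A and carbon 3 of ring B with the benzyl ether already in place and leave both aryl bromides untouched.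

3. Step 7 (global hydrogenolysis). The aryl ketones may be over-reduced to carbinols or methylene groups while the last benzyl ethers are still being cleaved, or the reaction may stall at partly benzylated stages. The fallback sets out from 14 and comes back at 15. BCl3 with pentamethylbenzene as benzyl cation scavenger (CH2Cl2, −78 °C, then MeOH quench) should cleave the five benzyl aryl ethers by Lewis acid dealkylation with no hydrogen present, so carbonyl reduction cannot occur, and the methyl ether should survive at this temperature. No new compound arises on the way (F0).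

**Further compounds**

F1 | step 6 | 1-(benzyloxy)-4-lithio-2-(4-lithio-2-methoxyphenoxy)benzene | COc1cc([Li])ccc1Oc1cc([Li])ccc1OCc1ccccc1
F2 | step 6 | 4-(benzyloxy)-3-(4-formyl-2-methoxyphenoxy)benzaldehyde | COc1cc(C=O)ccc1Oc1cc(C=O)ccc1OCc1ccccc1
F3 | step 6 | 1-[2,4-bis(benzyloxy)phenyl]ethanone | CC(=O)c1ccc(OCc2ccccc2)cc1OCc1ccccc1
F4 | step 6 | (E,E)-bis-chalcone pentabenzyl ether, (E)-1-[2,4-bis(benzyloxy)phenyl]-3-[4-(benzyloxy)-3-(4-{(E)-3-[2,4-bis(benzyloxy)phenyl]-3-oxoprop-1-enyl}-2-methoxyphenoxy)phenyl]prop-2-en-1-one | COc1cc(/C=C/C(=O)c2ccc(OCc3ccccc3)cc2OCc2ccccc2)ccc1Oc1cc(/C=C/C(=O)c2ccc(OCc3ccccc3)cc2OCc2ccccc2)ccc1OCc1ccccc1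
F5 | step 2 | [2-(benzyloxy)-5-bromophenyl]boronic acid | OB(O)c1cc(Br)ccc1OCc1ccccc1
F0 | step 7 | none | none
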